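The route rests on closing ring A across its C3=C4 bond. Ring A is a furan with hydrogen at C2 and C5 and carbon substituents only at C3 and C4, so ring-closing metathesis of a bis(2-substituted allyl) ether forms that bond, the ring and the complete 3,4-substitution pattern in one operation; dehydrogenation then gives the furan. The precursor is a diallyl ether whose two 1,1-disubstituted alkenes carry the furan-3-ylmethyl group (ring B) and a 3-silyloxypropyl chain. The chain is later grown into an (E,E)-dienyl iodide, joined to a chiral 2-methylpropanoate zinc reagent that supplies the (S) centre, and the (Z)-alkylidene butenolide is closed last from a terminal alkyne.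

Key step: step 4

Remark: read from the SMILES, the methyl-bearing stereocentre is (S), the chain alkenes are 4E and 6E and the exocyclic alkene is Z; the CH2–CH(CH3) unit between diene and butenolide is three carbons long with its branch, so it is supplied as a 2-methylpropanoate building block.

Step 1
Reactants: 1 3-bromofuran; 2 3-chloro-2-(chloromethyl)prop-1-ene
Product: 5 3-[2-(chloromethyl)prop-2-en-1-yl]furan, via furan-3-yllithium 3 (not isolated), via furan-3-ylmagnesium bromide 4 (not isolated)
Conditions: n-BuLi, THF, –78 °C; MgBr2·OEt2, –78 → –40 °C; then cannulated into 2 (3 equiv), CuI (5 mol%), THF, –40 °C → rt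
Reagents that add atoms: none
Why: Bromine–lithium exchange at –78 °C gives the 3-lithiofuran before it can migrate to C2, transmetalation to magnesium fixes it, and copper-catalysed allylic substitution on the symmetrical dichloride (direct and allylic displacement give the same product) should stop at monosubstitution because the dichloride is in excess.

Step 2
Reactants: 6 tert-butyl(dimethyl)(prop-2-en-1-yloxy)silane; 7 2-bromoprop-2-en-1-ol
Product: 9 5-{[tert-butyl(dimethyl)silyl]oxy}-2-methylidenepentan-1-ol, via alkylborane 8 (not isolated)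
Conditions: 9-BBN (0.5 M in THF), 0 °C → rt; then 7, Pd(dppf)Cl2 (3 mol%), aq. K3PO4, DMF, 50 °C
Reagents that add atoms: none
Why: Anti-Markovnikov hydroboration of the terminal alkene followed by B-alkyl Suzuki–Miyaura coupling with the 1,1-disubstituted vinyl bromide joins C(sp3) to C(sp2) under mildly basic conditions that tolerate the free allylic alcohol and the silyl ether.

Step 3
Reactants: 9 5-{[tert-butyl(dimethyl)silyl]oxy}-2-methylidenepentan-1-ol; 5 3-[2-(chloromethyl)prop-2-en-1-yl]furan
Product: 11 tert-butyl{[4-({[2-(furan-3-ylmethyl)prop-2-en-1-yl]oxy}methyl)pent-4-en-1-yl]oxy}dimethylsilane, via sodium alkoxide 10 (not isolated)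
Conditions: NaH, THF/DMF (4:1), 0 °C; then 5, Bu4NI (10 mol%), 0 °C → rt
Reagents that add atoms: none
Why: Williamson ether synthesis in which the primary allylic alkoxide displaces the primary allylic chloride, the direct and the allylic pathway being degenerate for this 2-substituted allyl chloride.

Step 4
Reactants: 11 tert-butyl{[4-({[2-(furan-3-ylmethyl)prop-2-en-1-yl]oxy}methyl)pent-4-en-1-yl]oxy}dimethylsilane
Product: 12 tert-butyl{3-[4-(furan-3-ylmethyl)-2,5-dihydrofuran-3-yl]propoxy}dimethylsilane
Conditions: (H2IMes)(PCy3)Cl2Ru=CHPh (second-generation Grubbs catalyst, 10 mol% in two portions), toluene (0.01 M), 80 °C, argon sparge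
Reagents that add atoms: none
Why: Ring-closing olefin metathesis: the catalyst exchanges its benzylidene for one of the two terminal methylidene units to give a substrate-bound Ru=C alkylidene, which undergoes intramolecular [2+2] cycloaddition with the second 1,1-disubstituted alkene, and cycloreversion of the four-membered metallacycle forms the C3=C4 bond and passes Ru=CH2 on, so that ethene is the only co-product. The closest known reaction type is the ring-closing metathesis of bis(2-alkylallyl) ethers, malonates and sulfonamides to five-membered rings with a tetrasubstituted alkene. The single ring, the 2,5-dihydrofuran that becomes ring A, closes at carbon between the two internal alkene carbons, the O1, C2 and C5 atoms being already joined in the ether, so no C–O bond is made and the 3,4-pattern cannot be scrambled. No stereocentre is formed. The selectivity needed is ring closure over intermolecular metathesis and over isomerisation of the allyl ether by Ru–H species; high dilution, removal of ethene by the argon stream, the low tendency of 1,1-disubstituted alkenes to homodimerise and the favourable five-membered ring size secure it, and aromatic ring B is not a metathesis substrate.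

Step 5
Reactants: 12 tert-butyl{3-[4-(furan-3-ylmethyl)-2,5-dihydrofuran-3-yl]propoxy}dimethylsilane
Product: 13 tert-butyl{3-[4-(furan-3-ylmethyl)furan-3-yl]propoxy}dimethylsilane
Conditions: DDQ (1.1 equiv), 1,4-dioxane, rt
Reagents that add atoms: none
Why: Dehydrogenation with DDQ, in which hydride abstraction from a ring CH2 that is both allylic and next to oxygen gives an oxocarbenium ion that loses a proton to aromatise, and this position should react well before the CH2 between the two furans when only one equivalent of oxidant is present.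

Step 6
Reactants: 13 tert-butyl{3-[4-(furan-3-ylmethyl)furan-3-yl]propoxy}dimethylsilane
Product: 14 3-[4-(furan-3-ylmethyl)furan-3-yl]propan-1-ol
Conditions: Bu4NF (1.2 equiv), THF, 0 °C → rt
Reagents that add atoms: none
Why: Fluoride-mediated desilylation cleaves the Si–O bond under conditions to which both furans are inert.

Step 7
Reactants: 14 3-[4-(furan-3-ylmethyl)furan-3-yl]propan-1-ol
Product: 15 3-[4-(furan-3-ylmethyl)furan-3-yl]propanal
Conditions: Dess–Martin periodinane (1.2 equiv), pyridine, CH2Cl2, 0 °C → rt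
Reagents that add atoms: none
Why: Dess–Martin oxidation of the primary alcohol stops at the aldehyde, and the pyridine buffer keeps the acetic acid released away from the acid-sensitive furans.

Step 8
Reactants: 15 3-[4-(furan-3-ylmethyl)furan-3-yl]propanal; 16 2-(triphenyl-λ5-phosphanylidene)propanal
Product: 17 (2E)-5-[4-(furan-3-ylmethyl)furan-3-yl]-2-methylpent-2-enal
Conditions: toluene, 90 °C
Reagents that add atoms: 2-(triphenyl-λ5-phosphanylidene)propanal (16), CC(C=O)=P(c1ccccc1)(c1ccccc1)c1ccccc1
Why: Wittig olefination with the stabilised formyl ylide should give the (E)-2-methyl enal, and the conjugated product aldehyde reacts much more slowly with the ylide than the saturated aldehyde does.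

Step 9
Reactants: 17 (2E)-5-[4-(furan-3-ylmethyl)furan-3-yl]-2-methylpent-2-enal; 18 triiodomethane
Product: 19 3-(furan-3-ylmethyl)-4-[(3E,5E)-6-iodo-4-methylhexa-3,5-dien-1-yl]furan
Conditions: CrCl2 (6 equiv), CHI3 (2 equiv), THF/1,4-dioxane, 0 °C → rt, dark
Reagents that add atoms: triiodomethane (18), IC(I)I
Why: Takai olefination, in which CHI(CrCl2)2 formed from iodoform and divalent chromium adds to the aldehyde and eliminates to the (E)-vinyl iodide, here an (E,E)-dienyl iodide, without touching the trisubstituted alkene or the furans.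

Step 10
Reactants: 19 3-(furan-3-ylmethyl)-4-[(3E,5E)-6-iodo-4-methylhexa-3,5-dien-1-yl]furan; 20 methyl (2R)-3-bromo-2-methylpropanoate
Product: 22 methyl (2S,4E,6E)-9-[4-(furan-3-ylmethyl)furan-3-yl]-2,6-dimethylnona-4,6-dienoate, via alkylzinc bromide 21 (not isolated)
Conditions: Zn dust (activated with 1,2-dibromoethane and Me3SiCl), 20, THF, 40 °C; then 19, Pd(PPh3)4 (5 mol%), THF, rt → 45 °C
Reagents that add atoms: none
Why: Zinc insertion into the primary C–Br bond gives an alkylzinc bromide whose α-stereocentre takes no part, and Negishi coupling with the dienyl iodide under zerovalent palladium keeps the alkene geometry, the change from (2R) in 20 to (2S) in 22 being only a change of CIP priorities at an untouched centre.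

Step 11
Reactants: 22 methyl (2S,4E,6E)-9-[4-(furan-3-ylmethyl)furan-3-yl]-2,6-dimethylnona-4,6-dienoate; 23 dimethyl (1-diazo-2-oxopropyl)phosphonate
Product: 26 3-[(3E,5E,8S)-4,8-dimethyldeca-3,5-dien-9-yn-1-yl]-4-(furan-3-ylmethyl)furan, via aluminium hemiacetal 24 (not isolated), via dienal 25 (not isolated)
Conditions: i-Bu2AlH (1.1 equiv), CH2Cl2, –78 °C; MeOH, –78 °C; then 23, K2CO3, MeOH, 0 °C → rt
Reagents that add atoms: dimethyl (1-diazo-2-oxopropyl)phosphonate (23), CC(=O)C(=[N+]=[N-])P(=O)(OC)OC
Why: Low-temperature reduction with i-Bu2AlH stops at the tetrahedral hemiacetal RCH(OMe)OAl(i-Bu)2, methanolysis releases the aldehyde, and Ohira–Bestmann (Seyferth–Gilbert) homologation in the same flask converts it to the terminal alkyne under mild carbonate conditions that should leave the α-methyl stereocentre intact.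

Step 12
Reactants: 27 methyl prop-2-ynoate; 28 formaldehyde
Product: 29 methyl (2Z)-2-(hydroxymethyl)-3-iodoprop-2-enoate
Conditions: MgI2 (1.2 equiv), CH2O (monomer from cracked paraformaldehyde, 3 equiv), CH2Cl2, –20 → 0 °C
Reagents that add atoms: formaldehyde (28), C=O; magnesium diiodide, [Mg+2].[I-].[I-]
Why: Iodo-aldol three-component reaction of the β-iodo Morita–Baylis–Hillman type, in which iodide adds to the ynoate and the resulting β-iodoallenolate is trapped at the α-carbon by formaldehyde, kinetic capture at low temperature placing iodine cis to the ester.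

Step 13
Reactants: 29 methyl (2Z)-2-(hydroxymethyl)-3-iodoprop-2-enoate
Product: 30 (2Z)-2-(hydroxymethyl)-3-iodoprop-2-enoic acid
Conditions: LiOH·H2O, THF/H2O (3:1), 0 °C; then aq. HCl to pH 2–3
Reagents that add atoms: lithium hydroxide, [Li+].[OH-]
Why: Saponification of the methyl ester at 0 °C, where the vinyl iodide has no α-hydrogen through which HI could be eliminated and the Z geometry should be kept.

Step 14
Reactants: 26 3-[(3E,5E,8S)-4,8-dimethyldeca-3,5-dien-9-yn-1-yl]-4-(furan-3-ylmethyl)furan; 30 (2Z)-2-(hydroxymethyl)-3-iodoprop-2-enoic acid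
Product: 32 (5Z)-5-{(2S,4E,6E)-9-[4-(furan-3-ylmethyl)furan-3-yl]-2,6-dimethylnona-4,6-dien-1-ylidene}-3-(hydroxymethyl)furan-2(5H)-one, via enynoic acid 31 (not isolated)
Conditions: Pd(PPh3)4 (5 mol%), CuI (10 mol%), Et3N (4 equiv), MeCN, rt, dark
Reagents that add atoms: none
Why: Tandem Sonogashira coupling and lactonisation, in which the carboxylate held cis to the new alkyne adds 5-exo-dig in an anti sense to give the (Z)-alkylidene butenolide, while the hydroxymethyl group is trans to the alkyne and cannot cyclise and the (S) centre is not touched.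

Compound list
1 | 3-bromofuran | Brc1ccoc1 | starting material
2 | 3-chloro-2-(chloromethyl)prop-1-ene | C=C(CCl)CCl | starting material
3 | furan-3-yllithium | [Li]c1ccoc1 | intermediate
4 | furan-3-ylmagnesium bromide | Br[Mg]c1ccoc1 | intermediate
5 | 3-[2-(chloromethyl)prop-2-en-1-yl]furan | C=C(CCl)Cc1ccoc1 | intermediate
6 | tert-butyl(dimethyl)(prop-2-en-1-yloxy)silane | C=CCO[Si](C)(C)C(C)(C)C | starting material
7 | 2-bromoprop-2-en-1-ol | C=C(Br)CO | starting material
8 | 9-{3-[(tert-butyldimethylsilyl)oxy]propyl}-9-borabicyclo[3.3.1]nonane | CC(C)(C)[Si](C)(C)OCCCB1C2CCCC1CCC2 | intermediate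
9 | 5-{[tert-butyl(dimethyl)silyl]oxy}-2-methylidenepentan-1-ol | C=C(CCCO[Si](C)(C)C(C)(C)C)CO | intermediate
10 | sodium 5-{[tert-butyl(dimethyl)silyl]oxy}-2-methylidenepentan-1-olate | C=C(CCCO[Si](C)(C)C(C)(C)C)C[O-].[Na+] | intermediate
11 | tert-butyl{[4-({[2-(furan-3-ylmethyl)prop-2-en-1-yl]oxy}methyl)pent-4-en-1-yl]oxy}dimethylsilane | C=C(CCCO[Si](C)(C)C(C)(C)C)COCC(=C)Cc1ccoc1 | intermediate
12 | tert-butyl{3-[4-(furan-3-ylmethyl)-2,5-dihydrofuran-3-yl]propoxy}dimethylsilane | CC(C)(C)[Si](C)(C)OCCCC1=C(Cc2ccoc2)COC1 | intermediate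
13 | tert-butyl{3-[4-(furan-3-ylmethyl)furan-3-yl]propoxy}dimethylsilane | CC(C)(C)[Si](C)(C)OCCCc1cocc1Cc1ccoc1 | intermediate
14 | 3-[4-(furan-3-ylmethyl)furan-3-yl]propan-1-ol | OCCCc1cocc1Cc1ccoc1 | intermediate
15 | 3-[4-(furan-3-ylmethyl)furan-3-yl]propanal | O=CCCc1cocc1Cc1ccoc1 | intermediate
16 | 2-(triphenyl-λ5-phosphanylidene)propanal | CC(C=O)=P(c1ccccc1)(c1ccccc1)c1ccccc1 | starting material
17 | (2E)-5-[4-(furan-3-ylmethyl)furan-3-yl]-2-methylpent-2-enal | O=C/C(C)=C/CCc1cocc1Cc1ccoc1 | intermediate
18 | triiodomethane (iodoform) | IC(I)I | starting material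
19 | 3-(furan-3-ylmethyl)-4-[(3E,5E)-6-iodo-4-methylhexa-3,5-dien-1-yl]furan | I/C=C/C(C)=C/CCc1cocc1Cc1ccoc1 | intermediate
20 | methyl (2R)-3-bromo-2-methylpropanoate | COC(=O)[C@@H](C)CBr | starting material
21 | bromo[(2R)-3-methoxy-2-methyl-3-oxopropyl]zinc | COC(=O)[C@@H](C)C[Zn]Br | intermediate
22 | methyl (2S,4E,6E)-9-[4-(furan-3-ylmethyl)furan-3-yl]-2,6-dimethylnona-4,6-dienoate | COC(=O)[C@@H](C)C/C=C/C(C)=C/CCc1cocc1Cc1ccoc1 | intermediate
23 | dimethyl (1-diazo-2-oxopropyl)phosphonate | CC(=O)C(=[N+]=[N-])P(=O)(OC)OC | starting material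
24 | bis(2-methylpropyl)aluminium (2S,4E,6E)-9-[4-(furan-3-ylmethyl)furan-3-yl]-1-methoxy-2,6-dimethylnona-4,6-dien-1-olate (both C1 epimers) | COC(O[Al](CC(C)C)CC(C)C)[C@@H](C)C/C=C/C(C)=C/CCc1cocc1Cc1ccoc1 | intermediate
25 | (2S,4E,6E)-9-[4-(furan-3-ylmethyl)furan-3-yl]-2,6-dimethylnona-4,6-dienal | O=C[C@@H](C)C/C=C/C(C)=C/CCc1cocc1Cc1ccoc1 | intermediate
26 | 3-[(3E,5E,8S)-4,8-dimethyldeca-3,5-dien-9-yn-1-yl]-4-(furan-3-ylmethyl)furan | C#C[C@@H](C)C/C=C/C(C)=C/CCc1cocc1Cc1ccoc1 | intermediate
27 | methyl prop-2-ynoate | C#CC(=O)OC | starting material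
28 | formaldehyde (monomer, from commercial paraformaldehyde) | C=O | starting material
29 | methyl (2Z)-2-(hydroxymethyl)-3-iodoprop-2-enoate | COC(=O)/C(CO)=C\I | intermediate
30 | (2Z)-2-(hydroxymethyl)-3-iodoprop-2-enoic acid | OC(=O)/C(CO)=C\I | intermediate
31 | (2Z,6S,8E,10E)-13-[4-(furan-3-ylmethyl)furan-3-yl]-2-(hydroxymethyl)-6,10-dimethyltrideca-2,8,10-trien-4-ynoic acid | OC/C(C(=O)O)=C/C#C[C@@H](C)C/C=C/C(C)=C/CCc1cocc1Cc1ccoc1 | intermediate
32 | (5Z)-5-{(2S,4E,6E)-9-[4-(furan-3-ylmethyl)furan-3-yl]-2,6-dimethylnona-4,6-dien-1-ylidene}-3-(hydroxymethyl)furan-2(5H)-one | CC(/C=C/C[C@H](C)/C=C1/C=C(CO)C(=O)O1)=C\CCc1cocc1Cc1ccoc1 | target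

Total step count: 14.
Longest linear sequence: 11 steps (steps 1, 3, 4, 5, 6, 7, 8, 9, 10, 11 and 14).

Steps most likely to fail

Step 4 (ring-closing metathesis). Turnover may stop because formation of the tetrasubstituted alkene is slow relative to catalyst decay, so that oligomers from intermolecular metathesis or enol ethers from double-bond migration build up. The fallback takes ring A from a preformed furan and only attaches its two substituents; it sets out from 1 and comes back to the route at 13. Furan-3-yllithium 3, made from 1 as in step 1, is formylated with DMF to furan-3-carbaldehyde F1. Commercial 3,4-dibromofuran is mono-exchanged with n-BuLi (Et2O, –78 °C) to (4-bromofuran-3-yl)lithium F2, which adds to F1 to give (4-bromofuran-3-yl)(furan-3-yl)methanol F3. Ionic deoxygenation (Et3SiH, CF3CO2H, CH2Cl2, –20 °C) should give 3-bromo-4-(furan-3-ylmethyl)furan F4, and B-alkyl Suzuki–Miyaura coupling of F4 with alkylborane 8 from step 2 (Pd(OAc)2, SPhos, aq. K3PO4, THF, 60 °C) should give 13.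

Step 12 (iodo-aldol with formaldehyde). Formaldehyde may oligomerise faster than the β-iodoallenolate captures it, or reversible iodide addition may erode the Z geometry. The fallback brings the hydroxymethyl carbon in by cross-coupling at the very end; it sets out from 27 and 26 and comes back at 32. Br2 adds anti to 27 (CH2Cl2, 0 °C) to give methyl (2E)-2,3-dibromoprop-2-enoate F5. Sonogashira coupling of 26 at the more reactive C3–Br bond (Pd(PPh3)4, CuI, Et3N, THF, rt) should give methyl (2E,6S,8E,10E)-2-bromo-13-[4-(furan-3-ylmethyl)furan-3-yl]-6,10-dimethyltrideca-2,8,10-trien-4-ynoate F6. LiOH (THF/H2O, 0 °C) gives (2E,6S,8E,10E)-2-bromo-13-[4-(furan-3-ylmethyl)furan-3-yl]-6,10-dimethyltrideca-2,8,10-trien-4-ynoic acid F7. AgNO3 (10 mol%, acetone, rt, dark) closes it 5-exo-dig to (5Z)-3-bromo-5-{(2S,4E,6E)-9-[4-(furan-3-ylmethyl)furan-3-yl]-2,6-dimethylnona-4,6-dien-1-ylidene}furan-2(5H)-one F8. Stille coupling with (tributylstannyl)methanol (Pd(PPh3)4, 1,4-dioxane, 80 °C) then replaces bromine by CH2OH and gives 32.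

Step 14 (tandem coupling and lactonisation). The carboxylate may close 6-endo to the 2-pyranone, the exocyclic alkene may form as a mixture of geometries, or the alkyne may homocouple under CuI. The fallback separates coupling from cyclisation; it sets out from 26 and ester 29 and comes back at 31. Sonogashira coupling (Pd(PPh3)2Cl2, CuI, Et3N, THF, rt) should give methyl (2Z,6S,8E,10E)-13-[4-(furan-3-ylmethyl)furan-3-yl]-2-(hydroxymethyl)-6,10-dimethyltrideca-2,8,10-trien-4-ynoate F9. Saponification (LiOH, THF/H2O, 0 °C) gives acid 31, now isolated, and AgNO3 (10 mol%, acetone, rt, dark) should close it 5-exo-dig by anti addition to 32.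

Further compounds
F1 | step 4 | furan-3-carbaldehyde | O=Cc1ccoc1
F2 | step 4 | (4-bromofuran-3-yl)lithium | [Li]c1cocc1Br
F3 | step 4 | (4-bromofuran-3-yl)(furan-3-yl)methanol | OC(c1ccoc1)c1cocc1Br
F4 | step 4 | 3-bromo-4-(furan-3-ylmethyl)furan | Brc1cocc1Cc1ccoc1
F5 | step 12 | methyl (2E)-2,3-dibromoprop-2-enoate | COC(=O)/C(Br)=C\Br
F6 | step 12 | methyl (2E,6S,8E,10E)-2-bromo-13-[4-(furan-3-ylmethyl)furan-3-yl]-6,10-dimethyltrideca-2,8,10-trien-4-ynoate | COC(=O)/C(Br)=C\C#C[C@@H](C)C/C=C/C(C)=C/CCc1cocc1Cc1ccoc1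
F7 | step 12 | (2E,6S,8E,10E)-2-bromo-13-[4-(furan-3-ylmethyl)furan-3-yl]-6,10-dimethyltrideca-2,8,10-trien-4-ynoic acid | OC(=O)/C(Br)=C\C#C[C@@H](C)C/C=C/C(C)=C/CCc1cocc1Cc1ccoc1
F8 | step 12 | (5Z)-3-bromo-5-{(2S,4E,6E)-9-[4-(furan-3-ylmethyl)furan-3-yl]-2,6-dimethylnona-4,6-dien-1-ylidene}furan-2(5H)-one | CC(/C=C/C[C@H](C)/C=C1/C=C(Br)C(=O)O1)=C\CCc1cocc1Cc1ccoc1
F9 | step 14 | methyl (2Z,6S,8E,10E)-13-[4-(furan-3-ylmethyl)furan-3-yl]-2-(hydroxymethyl)-6,10-dimethyltrideca-2,8,10-trien-4-ynoate | COC(=O)/C(CO)=C\C#C[C@@H](C)C/C=C/C(C)=C/CCc1cocc1Cc1ccoc1
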